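The route rests on cutting ring A and the five-membered ring at once: a ruthenium-catalysed (2+2+2) cycloaddition of a 1,6-diyne with ethoxyethyne forms C3a–C7a, C4–C5 and C6–C7 in one operation. It exploits the substitution pattern of ring A: the chain C1–C2–C3 leaves it from the neighbouring atoms C7a and C3a, and its oxygens sit at C5 and C7, meta to one another. The precursor is a hepta-1,6-diyne holding both aryl-bearing stereocentres (C1, C2), a silyloxy group at C3, a free alkyne terminus (future C4) and a pinacolboryl-capped terminus (future C7, boron later becoming oxygen). The benzylidene is attached afterwards by Ramberg–Bäcklund olefination; light sets the Z geometry last.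

Key step: step 7

Remarks
- Numbering: indane atoms are numbered as in the core of the target, C1 (4-oxyphenyl), C2 (3,5-dioxyphenyl), C3 (benzylidene carbon), ring A = C3a–C7a; dihydrobenzofuran atoms are primed.
- Assumption: Rh2(S-PTAD)4 is taken to deliver the (2R,3S)-cis-dihydrobenzofuran in step 14; should the sense be opposite, the equally available Rh2(R-PTAD)4 is used.
- Design: an alkynyl–boron bond does not survive base, fluoride or nucleophiles. The two alkyne termini are therefore told apart as dibromoalkene and C-silyl alkyne, boron is carried as a trifluoroborate through the desilylation, and the boronic ester is made directly before the cycloaddition.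
- Design: the C7 oxygen is ethylated so that both ring A oxygens carry the same group. Deprotection comes before the E-to-Z inversion because acid would return the Z alkene to E.

Step 1
Reactants: 1 3,5-dimethoxybenzaldehyde; 2 nitromethane
Product: 3 (E)-nitrostyrene
Conditions: NH4OAc, AcOH, 100 °C
Reagents that add atoms: none
Why: Henry condensation with in situ dehydration gives the thermodynamically favoured E-nitroalkene; no stereocentre is formed.

Step 2
Reactants: 3 (E)-nitrostyrene; 4 (4-methoxyphenyl)acetaldehyde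
Product: 6 syn nitro dibromoalkene, via Michael aldehyde 5 (not isolated)
Conditions: (R)-α,α-diphenylprolinol trimethylsilyl ether (10 mol%), 4-nitrophenol (10 mol%), toluene, 0 °C; crude solution added to preformed PPh3/CBr4/Zn in CH2Cl2, 0 °C
Reagents that add atoms: carbon tetrabromide, BrC(Br)(Br)Br
Why: Amine-catalysed Michael addition of the aldehyde enamine to the nitroalkene through a synclinal open transition state, with one enamine face shielded by the diarylsiloxymethyl group, should set C1 and C2 together as the syn (2R,3R) pair, and the base-free Ramirez dibromo-olefination (first stage of the Corey–Fuchs sequence) consumes the epimerisable α-aryl aldehyde at once.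

Step 3
Reactants: 6 syn nitro dibromoalkene
Product: 8 α-aryl aldehyde, via sodium nitronate 7 (not isolated)
Conditions: NaOMe, MeOH/THF, 0 °C; added to aq TiCl3, NH4OAc (pH 5), 0 → 20 °C
Reagents that add atoms: water, O
Why: Reductive Nef reaction, in which the nitronate is reduced by TiCl3 to the imine and hydrolysed under weakly acidic buffer, so that the dibromoalkene and the new α-aryl aldehyde (C2) are not exposed to base; 8 is used crude.

Step 4
Reactants: 8 α-aryl aldehyde
Product: 10 silyl ether of the propargylic alcohol, via lithium alkoxide 9 (not isolated)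
Conditions: ethynyltrimethylsilane, n-BuLi, THF, −78 °C; 8; then TBSOTf, −78 → 0 °C
Reagents that add atoms: ethynyltrimethylsilane (as its lithium acetylide), C#C[Si](C)(C)C; tert-butyldimethylsilyl trifluoromethanesulfonate, CC(C)(C)[Si](C)(C)OS(=O)(=O)C(F)(F)F
Why: 1,2-Addition of a lithium acetylide at low temperature outruns enolisation and the alkoxide is silylated in the same flask; the carbinol centre C3 is left uncontrolled on purpose because it becomes trigonal in step 20.

Step 5
Reactants: 10 silyl ether of the propargylic alcohol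
Product: 13 potassium alkynyltrifluoroborate, via lithium acetylide 11 (not isolated), via lithium trimethoxyborate 12 (not isolated)
Conditions: n-BuLi (2.1 equiv), THF, −78 °C; B(OMe)3, −78 → −20 °C; aq KHF2, 20 °C
Reagents that add atoms: trimethyl borate, COB(OC)OC; potassium hydrogen difluoride, F.[F-].[K+]
Why: Corey–Fuchs alkyne synthesis (bromine–lithium exchange, 1,2-shift, deprotonation) generates the acetylide only at the C1 side because the other alkyne is C-silylated, and borylation followed by KHF2 gives a tetracoordinate trifluoroborate that tolerates the next, basic step; the stereocentres are not touched at −78 °C with controlled stoichiometry.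

Step 6
Reactants: 13 potassium alkynyltrifluoroborate
Product: 15 boryl diyne, via desilylated trifluoroborate 14 (not isolated)
Conditions: K2CO3 (cat.), MeOH, 20 °C; evaporate; pinacol, TMSCl, MeCN, 0 → 20 °C; used without chromatography
Reagents that add atoms: pinacol, CC(C)(O)C(C)(C)O
Why: Base-catalysed methanolysis of the alkynylsilane frees the second terminus while boron is protected as the trifluoroborate, and fluoride abstraction by chlorotrimethylsilane in the presence of pinacol (trifluoroborate-to-boronate interconversion) then gives the alkynylboronic ester under base-free conditions.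

Step 7
Reactants: 15 boryl diyne; 16 ethoxyethyne
Product: 17 5-ethoxy-7-boryl indane
Conditions: Cp*RuCl(cod) (10 mol%), DCE, 20 °C; 15 added slowly to 16 (4 equiv)
Reagents that add atoms: none
Why: The Cp*RuCl fragment couples the two tethered alkynes of 15 oxidatively to a ruthenacycle fused to the future carbocycle (bond C3a–C7a), the ynol ether then inserts at the less hindered Ru–C4 side and reductive elimination releases the benzene (bonds C4–C5 and C6–C7). The closest known reaction is the Cp*RuCl(cod)-catalysed (2+2+2) cycloaddition of end-substituted 1,6-diynes with terminal alkynes, which tolerates alkynylboronates and is meta-selective. The five-membered ring closes by metal-templated cyclisation of the 1,6-diyne across its three-atom tether C1–C2–C3, and ring A closes by the formal [2+2+2] annulation with the third alkyne. No stereocentre is formed; C1 and C2 are spectators and C3 remains an epimer mixture. The step needs regioselectivity, ethoxy meta to boron, and the steric difference between the boryl-capped terminus (future C7) and the unsubstituted terminus (future C4) should secure it by directing the ethoxy-bearing carbon to C4. Slow addition of 15 to excess 16 should suppress self-trimerisation of the diyne.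

Step 8
Reactants: 17 5-ethoxy-7-boryl indane
Product: 19 5,7-diethoxy indane silyl ether, via sodium phenoxide 18 (not isolated)
Conditions: H2O2, NaOH, THF/H2O, 0 °C; Na2S2O3; then EtI, Bu4NBr (cat.), 40 °C
Reagents that add atoms: hydrogen peroxide, OO; iodoethane, CCI
Why: Alkaline peroxide oxidation of the aryl–boron bond (1,2-aryl shift from boron to oxygen, position retained) gives the C7 phenoxide, which is O-ethylated in the same flask (Williamson ether synthesis).

Step 9
Reactants: 19 5,7-diethoxy indane silyl ether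
Product: 20 indan-3-ol
Conditions: TBAF, THF, 20 °C
Reagents that add atoms: none
Why: Fluoride-mediated cleavage of the silyl ether; no other group in 19 reacts with TBAF.

Step 10
Reactants: 20 indan-3-ol
Product: 21 indan-3-yl thioacetate
Conditions: AcSH, ZnI2, DCE, 20 °C
Reagents that add atoms: thioacetic acid, CC(=O)S
Why: Zinc iodide-promoted substitution of a benzylic alcohol by thioacetic acid through the C3 benzylic cation, so both C3 epimers converge; sulfur is expected to enter trans to the C2 aryl group, a configuration that is erased in step 20.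

Step 11
Reactants: 22 5-bromo-2-hydroxybenzonitrile; 23 4-methoxybenzyl chloride
Product: 24 benzyl ether nitrile
Conditions: K2CO3, DMF, 60 °C
Reagents that add atoms: none
Why: Williamson etherification of the phenol; the benzylic CH2 introduced here becomes C2′.

Step 12
Reactants: 24 benzyl ether nitrile; 25 (3,5-dimethoxyphenyl)magnesium chloride
Product: 27 diaryl ketone, via magnesium ketiminate 26 (not isolated)
Conditions: THF, 0 → 60 °C; then 2 M HCl, 20 °C
Reagents that add atoms: water, O
Why: Grignard addition to the nitrile stops at the ketiminate, which dilute acid hydrolyses to the ketone without cleaving the benzyl ether or touching the aryl bromide.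

Step 13
Reactants: 27 diaryl ketone
Product: 28 hydrazone
Conditions: N2H4·H2O, AcOH (cat.), EtOH, 80 °C
Reagents that add atoms: hydrazine, NN
Why: Condensation of the ketone with hydrazine gives the N-unsubstituted hydrazone, the precursor of the diazo compound.

Step 14
Reactants: 28 hydrazone
Product: 30 cis-dihydrobenzofuran, via diaryldiazomethane 29 (not isolated)
Conditions: MnO2, CH2Cl2, 0 °C, filter; Rh2(S-PTAD)4 (1 mol%), CH2Cl2, 0 °C
Reagents that add atoms: none
Why: Oxidation to the diazo compound and intramolecular rhodium-carbene insertion into the benzylic ether C–H bond (donor/donor carbene C–H insertion, known for 2,3-diaryl dihydrobenzofurans) closes the furan ring; the chiral carboxylate ligands set C3′ and C2′ in the cis arrangement.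

Step 15
Reactants: 30 cis-dihydrobenzofuran
Product: 31 trans-dihydrobenzofuran
Conditions: BF3·OEt2, CH2Cl2, −20 → 0 °C
Reagents that add atoms: none
Why: Lewis acid-promoted reversible heterolysis of the C2′–O bond (a 4-methoxybenzylic aryl ether) and re-closure epimerises C2′ to the thermodynamically favoured trans isomer while C3′ is untouched (acid-mediated cis-to-trans isomerisation of 2-aryl dihydrobenzofurans).

Step 16
Reactants: 31 trans-dihydrobenzofuran
Product: 34 benzylic alcohol, via aryllithium 32 (not isolated), via aldehyde 33 (not isolated)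
Conditions: n-BuLi, THF, −78 °C; DMF; then MeOH, NaBH4, 0 °C
Reagents that add atoms: N,N-dimethylformamide, CN(C)C=O
Why: Bromine–lithium exchange and formylation of the aryllithium with DMF (Bouveault-type formylation), followed by borohydride reduction of the aldehyde in the same flask.

Step 17
Reactants: 34 benzylic alcohol
Product: 35 benzylic chloride
Conditions: PPh3, CCl4, CH2Cl2, 20 °C; used crude
Reagents that add atoms: carbon tetrachloride, ClC(Cl)(Cl)Cl
Why: Appel chlorination under neutral conditions, chosen because the electron-rich benzylic chloride and the acid-sensitive C2′–O bond tolerate neither acid nor heat.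

Step 18
Reactants: 21 indan-3-yl thioacetate; 35 benzylic chloride
Product: 37 sulfide, via sodium thiolate 36 (not isolated)
Conditions: NaOMe (1.0 equiv), THF/MeOH, 0 °C; then 35, DMF, 0 → 20 °C
Reagents that add atoms: none
Why: Methanolysis of the thioester gives the thiolate, which is alkylated by the benzylic chloride (SN2 thioether synthesis) under basic conditions, so the acid-labile dihydrobenzofuran never meets acid in the presence of a thiol.

Step 19
Reactants: 37 sulfide
Product: 38 sulfone
Conditions: mCPBA (2.2 equiv), NaHCO3, CH2Cl2, 0 °C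
Reagents that add atoms: 3-chloroperoxybenzoic acid, OOC(=O)c1cccc(Cl)c1
Why: Peracid oxidation of the sulfide through the sulfoxide to the sulfone; the buffer protects the dihydrobenzofuran.

Step 20
Reactants: 38 sulfone
Product: 41 E benzylidene indane, via chlorosulfone 39 (not isolated), via episulfone 40 (not isolated)
Conditions: KOH, CCl4, t-BuOH/H2O, 60 °C
Reagents that add atoms: none
Why: Ramberg–Bäcklund reaction with in situ α-chlorination, 1,3-elimination to the episulfone and loss of SO2 creates the C3=CH bond where olefination of the enolisable indanone would be unreliable; a benzylic sulfone should give mainly the E alkene, which step 22 corrects.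

Step 21
Reactants: 41 E benzylidene indane
Product: 42 E octaphenol
Conditions: BBr3 (excess), CH2Cl2, −78 → 20 °C; MeOH
Reagents that add atoms: none
Why: Lewis acid cleavage of all eight aryl alkyl ethers; the C2′–O bond may open reversibly but should re-close to the trans dihydrobenzofuran on work-up, and the E alkene is the acid-stable isomer.

Step 22
Reactants: 42 E octaphenol
Product: 43 target
Conditions: fac-Ir(ppy)3 (1 mol%), 450 nm LEDs, degassed MeCN/MeOH, 20 °C; preparative HPLC, 42 recycled
Reagents that add atoms: none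
Why: Triplet-sensitised contra-thermodynamic E-to-Z isomerisation of a stilbene-type alkene: the planar E isomer accepts triplet energy, whereas the Z isomer, twisted by the clash of the benzofuranyl ring with C4–H, should accumulate in the photostationary state; visible-light sensitisation avoids singlet photocyclisation and no stereocentre is involved.

Compound list
1 | 3,5-dimethoxybenzaldehyde | COc1cc(C=O)cc(OC)c1 | starting material
2 | nitromethane | C[N+](=O)[O-] | starting material
3 | (E)-1,3-dimethoxy-5-(2-nitrovinyl)benzene | COc1cc(/C=C/[N+](=O)[O-])cc(OC)c1 | intermediate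
4 | (4-methoxyphenyl)acetaldehyde | COc1ccc(CC=O)cc1 | starting material
5 | (2R,3R)-3-(3,5-dimethoxyphenyl)-2-(4-methoxyphenyl)-4-nitrobutanal (syn) | COc1ccc([C@H](C=O)[C@H](c2cc(OC)cc(OC)c2)C[N+](=O)[O-])cc1 | intermediate
6 | 1-[(2R,3S)-5,5-dibromo-3-(4-methoxyphenyl)-1-nitropent-4-en-2-yl]-3,5-dimethoxybenzene | COc1ccc([C@H](C=C(Br)Br)[C@H](c2cc(OC)cc(OC)c2)C[N+](=O)[O-])cc1 | intermediate
7 | sodium nitronate of 6 | COc1ccc([C@H](C=C(Br)Br)[C@H](c2cc(OC)cc(OC)c2)C=[N+]([O-])[O-])cc1.[Na+] | intermediate
8 | (2R,3S)-5,5-dibromo-2-(3,5-dimethoxyphenyl)-3-(4-methoxyphenyl)pent-4-enal | COc1ccc([C@H](C=C(Br)Br)[C@H](c2cc(OC)cc(OC)c2)C=O)cc1 | intermediate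
9 | lithium (3S,4R)-1,1-dibromo-4-(3,5-dimethoxyphenyl)-3-(4-methoxyphenyl)-7-(trimethylsilyl)hept-1-en-6-yn-5-olate, C5 epimers | COc1ccc([C@H](C=C(Br)Br)[C@H](c2cc(OC)cc(OC)c2)C([O-])C#C[Si](C)(C)C)cc1.[Li+] | intermediate
10 | (3S,4R)-1,1-dibromo-5-[(tert-butyldimethylsilyl)oxy]-4-(3,5-dimethoxyphenyl)-3-(4-methoxyphenyl)-7-(trimethylsilyl)hept-1-en-6-yne, C5 epimers | COc1ccc([C@H](C=C(Br)Br)[C@H](c2cc(OC)cc(OC)c2)C(O[Si](C)(C)C(C)(C)C)C#C[Si](C)(C)C)cc1 | intermediate
11 | lithium acetylide from 10 (C1-side alkyne lithiated, other alkyne C-silylated) | COc1ccc([C@H](C#C[Li])[C@H](c2cc(OC)cc(OC)c2)C(O[Si](C)(C)C(C)(C)C)C#C[Si](C)(C)C)cc1 | intermediate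
12 | lithium alkynyl(trimethoxy)borate from 11 | COc1ccc([C@H](C#C[B-](OC)(OC)OC)[C@H](c2cc(OC)cc(OC)c2)C(O[Si](C)(C)C(C)(C)C)C#C[Si](C)(C)C)cc1.[Li+] | intermediate
13 | potassium [(3R,4R)-5-[(tert-butyldimethylsilyl)oxy]-4-(3,5-dimethoxyphenyl)-3-(4-methoxyphenyl)-7-(trimethylsilyl)hepta-1,6-diyn-1-yl]trifluoroborate, C5 epimers | COc1ccc([C@H](C#C[B-](F)(F)F)[C@H](c2cc(OC)cc(OC)c2)C(O[Si](C)(C)C(C)(C)C)C#C[Si](C)(C)C)cc1.[K+] | intermediate
14 | potassium [(3R,4R)-5-[(tert-butyldimethylsilyl)oxy]-4-(3,5-dimethoxyphenyl)-3-(4-methoxyphenyl)hepta-1,6-diyn-1-yl]trifluoroborate, C5 epimers | COc1ccc([C@H](C#C[B-](F)(F)F)[C@H](c2cc(OC)cc(OC)c2)C(O[Si](C)(C)C(C)(C)C)C#C)cc1.[K+] | intermediate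
15 | 2-[(3R,4R)-5-[(tert-butyldimethylsilyl)oxy]-4-(3,5-dimethoxyphenyl)-3-(4-methoxyphenyl)hepta-1,6-diyn-1-yl]-4,4,5,5-tetramethyl-1,3,2-dioxaborolane, C5 epimers (key-step precursor) | COc1ccc([C@H](C#CB2OC(C)(C)C(C)(C)O2)[C@H](c2cc(OC)cc(OC)c2)C(O[Si](C)(C)C(C)(C)C)C#C)cc1 | intermediate
16 | ethoxyethyne | CCOC#C | starting material
17 | (1R,2R)-3-[(tert-butyldimethylsilyl)oxy]-2-(3,5-dimethoxyphenyl)-5-ethoxy-1-(4-methoxyphenyl)-7-(4,4,5,5-tetramethyl-1,3,2-dioxaborolan-2-yl)indane, C3 epimers (key-step product) | COc1ccc([C@@H]2c3c(B4OC(C)(C)C(C)(C)O4)cc(OCC)cc3C(O[Si](C)(C)C(C)(C)C)[C@H]2c2cc(OC)cc(OC)c2)cc1 | intermediate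
18 | sodium 7-phenoxide of the indane (C3 silyl ether, 5-ethoxy) | COc1ccc([C@@H]2c3c([O-])cc(OCC)cc3C(O[Si](C)(C)C(C)(C)C)[C@H]2c2cc(OC)cc(OC)c2)cc1.[Na+] | intermediate
19 | (1R,2R)-3-[(tert-butyldimethylsilyl)oxy]-2-(3,5-dimethoxyphenyl)-5,7-diethoxy-1-(4-methoxyphenyl)indane, C3 epimers | COc1ccc([C@@H]2c3c(OCC)cc(OCC)cc3C(O[Si](C)(C)C(C)(C)C)[C@H]2c2cc(OC)cc(OC)c2)cc1 | intermediate
20 | (1R,2R)-2-(3,5-dimethoxyphenyl)-5,7-diethoxy-1-(4-methoxyphenyl)indan-3-ol, C3 epimers | COc1ccc([C@@H]2c3c(OCC)cc(OCC)cc3C(O)[C@H]2c2cc(OC)cc(OC)c2)cc1 | intermediate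
21 | S-[(1R,2R)-2-(3,5-dimethoxyphenyl)-5,7-diethoxy-1-(4-methoxyphenyl)indan-3-yl] ethanethioate, C3 left open (trans to the C2 aryl expected) | COc1ccc([C@@H]2c3c(OCC)cc(OCC)cc3C(SC(C)=O)[C@H]2c2cc(OC)cc(OC)c2)cc1 | intermediate
22 | 5-bromo-2-hydroxybenzonitrile | N#Cc1cc(Br)ccc1O | starting material
23 | 1-(chloromethyl)-4-methoxybenzene | COc1ccc(CCl)cc1 | starting material
24 | 5-bromo-2-[(4-methoxybenzyl)oxy]benzonitrile | COc1ccc(COc2ccc(Br)cc2C#N)cc1 | intermediate
25 | (3,5-dimethoxyphenyl)magnesium chloride | COc1cc([Mg]Cl)cc(OC)c1 | starting material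
26 | N-chloromagnesio ketimine from 24 and 25 | COc1ccc(COc2ccc(Br)cc2C(=N[Mg]Cl)c2cc(OC)cc(OC)c2)cc1 | intermediate
27 | {5-bromo-2-[(4-methoxybenzyl)oxy]phenyl}(3,5-dimethoxyphenyl)methanone | COc1ccc(COc2ccc(Br)cc2C(=O)c2cc(OC)cc(OC)c2)cc1 | intermediate
28 | hydrazone of 27 | COc1ccc(COc2ccc(Br)cc2C(=NN)c2cc(OC)cc(OC)c2)cc1 | intermediate
29 | diaryldiazomethane from 28 | COc1ccc(COc2ccc(Br)cc2C(=[N+]=[N-])c2cc(OC)cc(OC)c2)cc1 | intermediate
30 | (2R,3S)-5-bromo-3-(3,5-dimethoxyphenyl)-2-(4-methoxyphenyl)-2,3-dihydro-1-benzofuran (cis) | Brc1ccc2c(c1)[C@H](c1cc(OC)cc(OC)c1)[C@H](c1ccc(OC)cc1)O2 | intermediate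
31 | (2S,3S)-5-bromo-3-(3,5-dimethoxyphenyl)-2-(4-methoxyphenyl)-2,3-dihydro-1-benzofuran (trans) | Brc1ccc2c(c1)[C@H](c1cc(OC)cc(OC)c1)[C@@H](c1ccc(OC)cc1)O2 | intermediate
32 | 5-lithio derivative of 31 | [Li]c1ccc2c(c1)[C@H](c1cc(OC)cc(OC)c1)[C@@H](c1ccc(OC)cc1)O2 | intermediate
33 | (2S,3S)-3-(3,5-dimethoxyphenyl)-2-(4-methoxyphenyl)-2,3-dihydro-1-benzofuran-5-carbaldehyde | O=Cc1ccc2c(c1)[C@H](c1cc(OC)cc(OC)c1)[C@@H](c1ccc(OC)cc1)O2 | intermediate
34 | [(2S,3S)-3-(3,5-dimethoxyphenyl)-2-(4-methoxyphenyl)-2,3-dihydro-1-benzofuran-5-yl]methanol | OCc1ccc2c(c1)[C@H](c1cc(OC)cc(OC)c1)[C@@H](c1ccc(OC)cc1)O2 | intermediate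
35 | (2S,3S)-5-(chloromethyl)-3-(3,5-dimethoxyphenyl)-2-(4-methoxyphenyl)-2,3-dihydro-1-benzofuran | ClCc1ccc2c(c1)[C@H](c1cc(OC)cc(OC)c1)[C@@H](c1ccc(OC)cc1)O2 | intermediate
36 | sodium (1R,2R)-2-(3,5-dimethoxyphenyl)-5,7-diethoxy-1-(4-methoxyphenyl)indane-3-thiolate | COc1ccc([C@@H]2c3c(OCC)cc(OCC)cc3C([S-])[C@H]2c2cc(OC)cc(OC)c2)cc1.[Na+] | intermediate
37 | sulfide: indane C3–S–CH2–C5′ of the (2S,3S)-dihydrobenzofuran, (1R,2R) in the indane | COc1ccc([C@@H]2c3c(OCC)cc(OCC)cc3C(SCc3ccc4c(c3)[C@H](c3cc(OC)cc(OC)c3)[C@@H](c3ccc(OC)cc3)O4)[C@H]2c2cc(OC)cc(OC)c2)cc1 | intermediate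
38 | sulfone of 37 | COc1ccc([C@@H]2c3c(OCC)cc(OCC)cc3C(S(=O)(=O)Cc3ccc4c(c3)[C@H](c3cc(OC)cc(OC)c3)[C@@H](c3ccc(OC)cc3)O4)[C@H]2c2cc(OC)cc(OC)c2)cc1 | intermediate
39 | α-chlorosulfone (chlorine on the exocyclic benzylic carbon) | COc1ccc([C@@H]2c3c(OCC)cc(OCC)cc3C(S(=O)(=O)C(Cl)c3ccc4c(c3)[C@H](c3cc(OC)cc(OC)c3)[C@@H](c3ccc(OC)cc3)O4)[C@H]2c2cc(OC)cc(OC)c2)cc1 | intermediate
40 | episulfone (thiirane 1,1-dioxide spiro-fused at C3) | COc1ccc([C@@H]2c3c(OCC)cc(OCC)cc3C4(C(c5ccc6c(c5)[C@H](c5cc(OC)cc(OC)c5)[C@@H](c5ccc(OC)cc5)O6)S4(=O)=O)[C@H]2c2cc(OC)cc(OC)c2)cc1 | intermediate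
41 | (1R,2R,3E)-3-{[(2S,3S)-3-(3,5-dimethoxyphenyl)-2-(4-methoxyphenyl)-2,3-dihydro-1-benzofuran-5-yl]methylidene}-2-(3,5-dimethoxyphenyl)-5,7-diethoxy-1-(4-methoxyphenyl)indane | COc1ccc([C@@H]2c3c(OCC)cc(OCC)cc3/C(=C/c3ccc4c(c3)[C@H](c3cc(OC)cc(OC)c3)[C@@H](c3ccc(OC)cc3)O4)[C@H]2c2cc(OC)cc(OC)c2)cc1 | intermediate
42 | E isomer of the target (octaphenol) | Oc1ccc([C@@H]2c3c(O)cc(O)cc3/C(=C/c3ccc4c(c3)[C@H](c3cc(O)cc(O)c3)[C@@H](c3ccc(O)cc3)O4)[C@H]2c2cc(O)cc(O)c2)cc1 | intermediate
43 | CNP0184753.4: (1Z,2R,3R)-2-(3,5-dihydroxyphenyl)-1-{[(2S,3S)-3-(3,5-dihydroxyphenyl)-2-(4-hydroxyphenyl)-2,3-dihydro-1-benzofuran-5-yl]methylidene}-3-(4-hydroxyphenyl)-2,3-dihydro-1H-indene-4,6-diol | Oc1ccc([C@@H]2c3c(O)cc(O)cc3/C(=C\c3ccc4c(c3)[C@H](c3cc(O)cc(O)c3)[C@@H](c3ccc(O)cc3)O4)[C@H]2c2cc(O)cc(O)c2)cc1 | target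

Total step count: 22. Longest linear sequence: 15 steps (steps 1–10, then 18–22); the dihydrobenzofuran branch (steps 11–17) joins at step 18.

Steps most likely to fail

Step 7. The polarised ynol ether may insert according to its electronic bias instead of the steric one and place the ethoxy group next to boron (C6). It may also bind ruthenium unproductively, or the alkynyl–boron bond may be lost by protodeboronation before cyclisation. The fallback sets out from 15 and takes both ring A oxygens from boron. The same Cp*RuCl(cod)-catalysed cycloaddition is run with commercial ethynylboronic acid pinacol ester, a partner that adds to end-substituted 1,6-diynes under steric, meta-selective control, and should give the 5,7-bis(pinacolboryl)indane F1. Alkaline H2O2 converts it into the indane-5,7-diol F2 (formed as its disodium salt, not isolated), and twofold O-ethylation with EtI in the same flask comes back to the route at 19.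

Step 2. The α-aryl aldehyde may epimerise at C1 through its enamine while the amine catalyst is still present, so that the syn/anti ratio erodes before the olefination traps it. The fallback sets out from 3 and replaces the aldehyde donor by a configurationally robust imide. (R)-4-Benzyl-1,3-oxazolidin-2-one is N-acylated with (4-methoxyphenyl)acetyl chloride (n-BuLi, THF, −78 °C) to the acyl oxazolidinone F3. Its chlorotitanium enolate (TiCl4, i-Pr2NEt, CH2Cl2, −78 °C) adds to 3 in an auxiliary-controlled Michael reaction, expected to be syn through the same synclinal approach, to give the imide adduct F4. LiBH4 removes the auxiliary and gives the nitro alcohol F5, which can be purified without risk. Oxidation with Dess–Martin periodinane (NaHCO3) to 5 and immediate Ramirez olefination come back to the route at 6.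

Step 10. Ionisation at C3 may be slow, or the cation may lose the C2 proton and drain into the 2-arylindene. The fallback sets out from 20 and avoids the cation. Oxidation with Dess–Martin periodinane gives the indan-3-one F6, in which C2 is α to the carbonyl and settles trans to C1 under mild base, so a C2 epimer would be repaired as well. NaBH4 reduction from the face opposite the C2 aryl group gives the 2,3-cis indanol F7. Mitsunobu displacement with thioacetic acid (PPh3, DIAD, THF, 0 °C) inverts C3 and comes back to the route at 21, as its all-trans (3R) epimer.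

Further compounds
F1 | step 7 | (1R,2R)-3-[(tert-butyldimethylsilyl)oxy]-2-(3,5-dimethoxyphenyl)-1-(4-methoxyphenyl)-5,7-bis(4,4,5,5-tetramethyl-1,3,2-dioxaborolan-2-yl)indane, C3 epimers | COc1ccc([C@@H]2c3c(B4OC(C)(C)C(C)(C)O4)cc(B4OC(C)(C)C(C)(C)O4)cc3C(O[Si](C)(C)C(C)(C)C)[C@H]2c2cc(OC)cc(OC)c2)cc1
F2 | step 7 | (1R,2R)-3-[(tert-butyldimethylsilyl)oxy]-2-(3,5-dimethoxyphenyl)-1-(4-methoxyphenyl)indane-5,7-diol, C3 epimers | COc1ccc([C@@H]2c3c(O)cc(O)cc3C(O[Si](C)(C)C(C)(C)C)[C@H]2c2cc(OC)cc(OC)c2)cc1
F3 | step 2 | (R)-4-benzyl-3-[(4-methoxyphenyl)acetyl]-1,3-oxazolidin-2-one | COc1ccc(CC(=O)N2[C@H](Cc3ccccc3)COC2=O)cc1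
F4 | step 2 | (R)-4-benzyl-3-[(2R,3R)-3-(3,5-dimethoxyphenyl)-2-(4-methoxyphenyl)-4-nitrobutanoyl]-1,3-oxazolidin-2-one | COc1ccc([C@H](C(=O)N2[C@H](Cc3ccccc3)COC2=O)[C@H](c2cc(OC)cc(OC)c2)C[N+](=O)[O-])cc1
F5 | step 2 | (2R,3R)-3-(3,5-dimethoxyphenyl)-2-(4-methoxyphenyl)-4-nitrobutan-1-ol | COc1ccc([C@H](CO)[C@H](c2cc(OC)cc(OC)c2)C[N+](=O)[O-])cc1
F6 | step 10 | (1R,2R)-2-(3,5-dimethoxyphenyl)-5,7-diethoxy-1-(4-methoxyphenyl)indan-3-one | COc1ccc([C@@H]2c3c(OCC)cc(OCC)cc3C(=O)[C@H]2c2cc(OC)cc(OC)c2)cc1
F7 | step 10 | (1R,2R,3S)-2-(3,5-dimethoxyphenyl)-5,7-diethoxy-1-(4-methoxyphenyl)indan-3-ol (2,3-cis) | COc1ccc([C@@H]2c3c(OCC)cc(OCC)cc3[C@@H](O)[C@H]2c2cc(OC)cc(OC)c2)cc1
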